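**Plan**

- Cuts: the C15 acid and the C18 acetate go back to a silyl ether and a methyl ester. Ring A is opened at C4–C5 (palladium coupling of an ester enolate with a C5 enol triflate) and its C3–C4 unit is removed by cross-metathesis. The last cut takes away C9–C11 and C10–C1 together.
- Enabling feature: with C5 as a ketone, ring B is a cyclohexanone in which the quaternary C9 is the β-carbon and C10 the α-carbon, and the C8 methyl centre sits beside C9. The enone C5(=O)–C10=C9 can therefore take the side chain at C9 and an allyl group at C10 in one pot, with C8 directing.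
- Forward order: ring B is made first (anisole to (S)-3,4-dimethylcyclohexenone). The C11–C15 chain and the allyl group are joined to it in step 10, ring A is closed last in step 16, then C18 and C15 are adjusted.
- Stereochemistry: C8 from amine-catalysed asymmetric isomerisation; C13 from desymmetrised 3-methylglutaric anhydride; C9 by copper-mediated addition anti to the C8 methyl group; C10 by kinetic protonation of a ring B α′-enolate (step 12); C4 in the palladium ring closure.

Key step: step 10

Remark on the chemistry: halimane numbering is used (C18 = the oxygenated carbon on C4); the catalysts of steps 3 and 4 are the pseudoenantiomers that lead to the S products; the allylation in step 10 is assumed not to fix C10 (attack anti to the two cis methyl groups is expected, and the two C10 epimers of the ketone are close in energy), so C10 is set separately in step 12.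

**Route**

Step 1
Reactants: 1 3,4-dimethylanisole
Product: 2 1-methoxy-4,5-dimethylcyclohexa-1,4-diene
Conditions: Li, NH3 (l), t-BuOH, THF, −78 → −33 °C
Reagents that add atoms: none
Why: Birch reduction of an anisole protonates the ring ortho and meta to the methoxy group and leaves the methoxy- and methyl-bearing carbons sp2, so the unconjugated 1,4-diene should form as one regioisomer.

Step 2
Reactants: 2 1-methoxy-4,5-dimethylcyclohexa-1,4-diene
Product: 3 3,4-dimethylcyclohex-3-en-1-one
Conditions: oxalic acid (cat.), acetone/H2O, rt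
Reagents that add atoms: water, O
Why: Mild acid hydrolysis of the enol ether (C-protonation, hydration of the oxocarbenium ion, loss of methanol) should free the β,γ-unsaturated ketone without moving the tetrasubstituted alkene into conjugation.

Step 3
Reactants: 3 3,4-dimethylcyclohex-3-en-1-one
Product: 4 (S)-3,4-dimethylcyclohex-2-en-1-one
Conditions: chiral primary amine–tertiary amine catalyst of the cinchona class (10 mol %, pseudoenantiomer giving S), carboxylic acid co-catalyst, toluene, rt
Reagents that add atoms: none
Why: Amine-catalysed asymmetric alkene isomerisation, in which the primary amine forms a dienamine and the protonated tertiary amine delivers the proton to the γ-carbon on one face, should set C8 under catalyst control and give the conjugated enone after hydrolysis of the iminium ion.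

Step 4
Reactants: 5 3-methylglutaric anhydride
Product: 6 (S)-5-methoxy-3-methyl-5-oxopentanoic acid
Conditions: MeOH (10 equiv), (DHQD)2AQN or (DHQ)2AQN (10 mol %, the one giving the S acid), Et2O, −40 °C
Reagents that add atoms: methanol, CO
Why: Catalytic asymmetric alcoholysis (desymmetrisation) of a prochiral cyclic anhydride, in which the chiral base selects one of the two enantiotopic carbonyl groups, should fix the future C13 centre under catalyst control.

Step 5
Reactants: 6 (S)-5-methoxy-3-methyl-5-oxopentanoic acid
Product: 7 methyl (S)-5-hydroxy-3-methylpentanoate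
Conditions: BH3·SMe2, THF, 0 °C → rt; aqueous work-up, used crude
Reagents that add atoms: none
Why: Chemoselective borane reduction of a carboxylic acid beside a methyl ester should give the hydroxy ester, which is silylated at once to forestall lactonisation.

Step 6
Reactants: 7 methyl (S)-5-hydroxy-3-methylpentanoate
Product: 8 methyl (S)-3-methyl-5-(triisopropylsilyloxy)pentanoate
Conditions: TIPSCl, imidazole, DMF, rt
Reagents that add atoms: triisopropylsilyl chloride, CC(C)[Si](Cl)(C(C)C)C(C)C
Why: Standard silylation of a primary alcohol, with TIPS chosen because it should survive Grignard formation, amide bases, hydride and the Ru and Pd catalysts used later.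

Step 7
Reactants: 8 methyl (S)-3-methyl-5-(triisopropylsilyloxy)pentanoate
Product: 9 (R)-3-methyl-5-(triisopropylsilyloxy)pentan-1-ol
Conditions: LiAlH4, Et2O, 0 °C
Reagents that add atoms: none
Why: Hydride reduction of the ester to the primary alcohol leaves the silyl ether and the remote stereocentre untouched (the descriptor changes only through the priority rules).

Step 8
Reactants: 9 (R)-3-methyl-5-(triisopropylsilyloxy)pentan-1-ol
Product: 10 (S)-(5-bromo-3-methylpentyloxy)triisopropylsilane
Conditions: CBr4, PPh3, CH2Cl2, 0 °C
Reagents that add atoms: carbon tetrabromide, BrC(Br)(Br)Br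
Why: Appel bromination is an SN2 displacement at a primary carbon under nearly neutral conditions that a TIPS ether tolerates.

Step 9
Reactants: 10 (S)-(5-bromo-3-methylpentyloxy)triisopropylsilane
Product: 11 (S)-[3-methyl-5-(triisopropylsilyloxy)pentyl]magnesium bromide (THF solution, titrated)
Conditions: Mg turnings, I2 (cat.), THF, 40 °C
Reagents that add atoms: magnesium, [Mg]
Why: Magnesium insertion into a primary alkyl bromide (Grignard formation) should proceed without affecting the silyl ether or the γ-stereocentre.

Step 10
Reactants: 4 (S)-3,4-dimethylcyclohex-2-en-1-one; 11 side-chain Grignard reagent; 12 allyl bromide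
Product: 14 (2RS,3R,4S)-2-allyl-3,4-dimethyl-3-[(3R)-3-methyl-5-(triisopropylsilyloxy)pentyl]cyclohexan-1-one as both C10 epimers, via bromomagnesium enolate 13 (not isolated)
Conditions: 11 (1.3 equiv), CuBr·SMe2 (10 mol %), THF, −40 → −20 °C; then DMPU, 12 (3 equiv), −40 °C → rt
Reagents that add atoms: none
Why: The alkylcopper species formed from the Grignard reagent complexes the enone, adds oxidatively at C9 and reductively eliminates to give the C9–C11 bond and the regiodefined bromomagnesium enolate 13, which DMPU activates for SN2 C-allylation at C10 (C10–C1). The closest known reaction type is the copper-mediated vicinal difunctionalisation of 4-substituted 3-methylcyclohex-2-enones, that is conjugate addition of a Grignard reagent followed by trapping of the enolate with an allyl halide. No ring is closed. C9 is controlled by C8: allylic 1,2-strain with the C9 methyl group holds the C8 methyl group pseudoaxial in the enone, so the reagent enters axially on the opposite face and the side chain ends up trans to the C8 methyl group, with the two methyl groups cis. At C10 the allyl bromide is expected to approach anti to the two cis methyl groups, so this step should give mainly the 10-epimer beside the target isomer; both are carried on and C10 is reset in step 12. The step needs 1,4- over 1,2-addition (copper secures it) and mono-C-allylation at C10 only (the enolate is generated regiospecifically across C5–C10 and C6 is never deprotonated under these conditions).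

Step 11
Reactants: 14 allyl ketone (both C10 epimers)
Product: 17 (4S,5R,6RS)-6-allyl-4,5-dimethyl-5-[(3R)-3-methyl-5-(triisopropylsilyloxy)pentyl]cyclohex-2-en-1-one as both C10 epimers, via lithium enolate 15 (not isolated), via sulfilimine adduct 16 (not isolated)
Conditions: LDA (1.15 equiv), THF, −78 °C; then N-tert-butylbenzenesulfinimidoyl chloride (1.3 equiv), −78 °C
Reagents that add atoms: none
Why: Mukaiyama dehydrogenation: the kinetic lithium enolate (deprotonation at the unhindered C6 methylene, not at the tertiary C10) is sulfenylated and the adduct undergoes syn-elimination at low temperature to the C6–C7 enone, which leaves C10–H as the only enolisable α-hydrogen.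

Step 12
Reactants: 17 ring B enone (both C10 epimers)
Product: 19 (4S,5R,6S)-6-allyl-4,5-dimethyl-5-[(3R)-3-methyl-5-(triisopropylsilyloxy)pentyl]cyclohex-2-en-1-one, via lithium dienolate 18 (not isolated)
Conditions: LDA (1.3 equiv), THF, −78 → −40 °C; then 2,6-di-tert-butyl-4-methylphenol (3 equiv) in THF, −78 °C
Reagents that add atoms: none
Why: Kinetic α′-deprotonation of the cyclohexenone gives the cross-conjugated dienolate with C10 trigonal, and irreversible C-protonation by the hindered phenol at −78 °C (kinetic protonation under substrate control) should occur on the face opposite to the cis C8 and C9 methyl groups, which places the allyl group cis to both methyl groups as in the target.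

Step 13
Reactants: 19 ring B enone (C10 set); 20 methyl 2-methylbut-3-enoate (racemic)
Product: 21 methyl (3E)-5-{(1S,5S,6R)-5,6-dimethyl-6-[(3R)-3-methyl-5-(triisopropylsilyloxy)pentyl]-2-oxocyclohex-3-en-1-yl}-2-methylpent-3-enoate (C4 epimers, mainly E)
Conditions: 20 (5 equiv), Hoveyda–Grubbs II (5 mol %), CH2Cl2, 40 °C
Reagents that add atoms: none
Why: Olefin cross-metathesis of the terminal allyl group with an excess of the more hindered α-branched vinyl partner should give the C2=C3 alkene, while the ring enone alkene is unreactive and the alkene geometry and the ester α-configuration are erased later.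

Step 14
Reactants: 21 enone ester
Product: 22 methyl 5-{(1S,2R,3S)-2,3-dimethyl-2-[(3R)-3-methyl-5-(triisopropylsilyloxy)pentyl]-6-oxocyclohexyl}-2-methylpentanoate (C4 epimers)
Conditions: H2 (1 atm), 10% Pd/C, EtOAc, rt
Reagents that add atoms: none
Why: Heterogeneous hydrogenation should saturate the chain alkene and the conjugated ring alkene under neutral conditions that leave the ketone, the ester, the silyl ether and the C10 centre untouched.

Step 15
Reactants: 22 keto ester
Product: 24 methyl 5-{(1S,5S,6R)-5,6-dimethyl-6-[(3R)-3-methyl-5-(triisopropylsilyloxy)pentyl]-2-(trifluoromethylsulfonyloxy)cyclohex-2-en-1-yl}-2-methylpentanoate, via potassium enolate 23 (not isolated)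
Conditions: KHMDS (1.1 equiv), THF, −78 °C (ketone added to base); then PhNTf2, −78 → 0 °C
Reagents that add atoms: N-phenylbis(trifluoromethanesulfonimide), O=S(=O)(N(c1ccccc1)S(=O)(=O)C(F)(F)F)C(F)(F)F
Why: Kinetic enolisation removes a proton from the C6 methylene faster than from the hindered tertiary C10–H or the less acidic ester, and O-sulfonylation then gives the C5–C6 enol triflate (kinetic enol triflate formation).

Step 16
Reactants: 24 enol triflate
Product: 26 methyl (4R,8S,9R,10S,13R)-15-(triisopropylsilyloxy)halim-5-en-18-oate, via lithium ester enolate 25 (not isolated)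
Conditions: LiNCy2 (1.5 equiv), Pd(dba)2 (5 mol %), P(t-Bu)3 (6 mol %), toluene, 0 °C → rt
Reagents that add atoms: none
Why: Palladium-catalysed intramolecular α-alkenylation of an ester enolate (oxidative addition to the enol triflate, transmetalation of the lithium enolate, C–C reductive elimination) forms C4–C5, the quaternary C4 and ring A with the alkene fixed at C5–C6; the ester is expected to take the axial site on the face of C10–H, with the methyl group equatorial, in a chair-like palladacycle, but this 1,3-induction is the least secure in the route.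

Step 17
Reactants: 26 bicyclic ester
Product: 27 (4R,8S,9R,10S,13R)-15-(triisopropylsilyloxy)halim-5-en-18-ol
Conditions: LiAlH4, THF, 0 °C → rt
Reagents that add atoms: none
Why: Hydride reduction of the hindered neopentyl-type methyl ester should give the primary alcohol with the silyl ether and the trisubstituted alkene inert.

Step 18
Reactants: 27 C18 alcohol
Product: 28 (4R,8S,9R,10S,13R)-18-acetoxy-15-(triisopropylsilyloxy)halim-5-ene
Conditions: Ac2O, pyridine, DMAP (cat.), CH2Cl2, rt
Reagents that add atoms: acetic anhydride, CC(=O)OC(C)=O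
Why: DMAP-catalysed acylation of a primary alcohol is reliable even at a neopentyl position.

Step 19
Reactants: 28 acetate silyl ether
Product: 29 (4R,8S,9R,10S,13R)-18-acetoxyhalim-5-en-15-ol
Conditions: HF·pyridine, pyridine, THF, 0 °C → rt
Reagents that add atoms: none
Why: Buffered fluoride cleavage of the primary TIPS ether should spare the acetate and the alkene.

Step 20
Reactants: 29 C15 alcohol
Product: 31 (4R,8S,9R,10S,13R)-18-acetoxyhalim-5-en-15-oic acid (target), via aldehyde 30 (not isolated)
Conditions: TEMPO (20 mol %), PhI(OAc)2 (2.5 equiv), MeCN/H2O 1:1, rt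
Reagents that add atoms: water, O
Why: Oxoammonium (TEMPO) oxidation in aqueous acetonitrile takes the primary alcohol through the aldehyde hydrate to the carboxylic acid without touching the acetate, the trisubstituted alkene or the C13 centre.

**Compound list**

1 | 3,4-dimethylanisole | COc1ccc(C)c(C)c1 | starting material
2 | 1-methoxy-4,5-dimethylcyclohexa-1,4-diene | COC1=CCC(C)=C(C)C1 | intermediate
3 | 3,4-dimethylcyclohex-3-en-1-one | O=C1CC(C)=C(C)CC1 | intermediate
4 | (S)-3,4-dimethylcyclohex-2-en-1-one | O=C1C=C(C)[C@@H](C)CC1 | intermediate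
5 | 3-methylglutaric anhydride | CC1CC(=O)OC(=O)C1 | starting material
6 | (S)-5-methoxy-3-methyl-5-oxopentanoic acid | COC(=O)C[C@@H](C)CC(=O)O | intermediate
7 | methyl (S)-5-hydroxy-3-methylpentanoate | COC(=O)C[C@@H](C)CCO | intermediate
8 | methyl (S)-3-methyl-5-(triisopropylsilyloxy)pentanoate | COC(=O)C[C@@H](C)CCO[Si](C(C)C)(C(C)C)C(C)C | intermediate
9 | (R)-3-methyl-5-(triisopropylsilyloxy)pentan-1-ol | OCC[C@@H](C)CCO[Si](C(C)C)(C(C)C)C(C)C | intermediate
10 | (S)-(5-bromo-3-methylpentyloxy)triisopropylsilane | BrCC[C@@H](C)CCO[Si](C(C)C)(C(C)C)C(C)C | intermediate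
11 | (S)-[3-methyl-5-(triisopropylsilyloxy)pentyl]magnesium bromide | Br[Mg]CC[C@@H](C)CCO[Si](C(C)C)(C(C)C)C(C)C | intermediate
12 | allyl bromide | C=CCBr | starting material
13 | bromomagnesium C5–C10 enolate of the conjugate adduct, (3R,4S) in the ring, side chain trans to the C8 methyl group | C1=C(O[Mg]Br)CC[C@H](C)[C@@]1(C)CC[C@@H](C)CCO[Si](C(C)C)(C(C)C)C(C)C | intermediate
14 | (2RS,3R,4S)-2-allyl-3,4-dimethyl-3-[(3R)-3-methyl-5-(triisopropylsilyloxy)pentyl]cyclohexan-1-one, both C10 epimers | C=CCC1C(=O)CC[C@H](C)[C@@]1(C)CC[C@@H](C)CCO[Si](C(C)C)(C(C)C)C(C)C | intermediate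
15 | kinetic lithium C5–C6 enolate of 14 | C=CCC1C(O[Li])=CC[C@H](C)[C@@]1(C)CC[C@@H](C)CCO[Si](C(C)C)(C(C)C)C(C)C | intermediate
16 | C6 N-tert-butyl-S-phenylsulfilimine adduct of 14 | C=CCC1C(=O)C(S(=NC(C)(C)C)c2ccccc2)C[C@H](C)[C@@]1(C)CC[C@@H](C)CCO[Si](C(C)C)(C(C)C)C(C)C | intermediate
17 | (4S,5R,6RS)-6-allyl-4,5-dimethyl-5-[(3R)-3-methyl-5-(triisopropylsilyloxy)pentyl]cyclohex-2-en-1-one, both C10 epimers | C=CCC1C(=O)C=C[C@H](C)[C@@]1(C)CC[C@@H](C)CCO[Si](C(C)C)(C(C)C)C(C)C | intermediate
18 | cross-conjugated lithium dienolate of 17 (C10 trigonal) | C=CCC1=C(O[Li])C=C[C@H](C)[C@@]1(C)CC[C@@H](C)CCO[Si](C(C)C)(C(C)C)C(C)C | intermediate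
19 | (4S,5R,6S)-6-allyl-4,5-dimethyl-5-[(3R)-3-methyl-5-(triisopropylsilyloxy)pentyl]cyclohex-2-en-1-one, allyl cis to both ring methyl groups | C=CC[C@@H]1C(=O)C=C[C@H](C)[C@@]1(C)CC[C@@H](C)CCO[Si](C(C)C)(C(C)C)C(C)C | intermediate
20 | methyl 2-methylbut-3-enoate (racemic) | C=CC(C)C(=O)OC | starting material
21 | methyl (3E)-5-{(1S,5S,6R)-5,6-dimethyl-6-[(3R)-3-methyl-5-(triisopropylsilyloxy)pentyl]-2-oxocyclohex-3-en-1-yl}-2-methylpent-3-enoate, C4 epimers | COC(=O)C(C)/C=C/C[C@@H]1C(=O)C=C[C@H](C)[C@@]1(C)CC[C@@H](C)CCO[Si](C(C)C)(C(C)C)C(C)C | intermediate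
22 | methyl 5-{(1S,2R,3S)-2,3-dimethyl-2-[(3R)-3-methyl-5-(triisopropylsilyloxy)pentyl]-6-oxocyclohexyl}-2-methylpentanoate, C4 epimers | COC(=O)C(C)CCC[C@@H]1C(=O)CC[C@H](C)[C@@]1(C)CC[C@@H](C)CCO[Si](C(C)C)(C(C)C)C(C)C | intermediate
23 | potassium C5–C6 enolate of 22 | COC(=O)C(C)CCC[C@@H]1C(O[K])=CC[C@H](C)[C@@]1(C)CC[C@@H](C)CCO[Si](C(C)C)(C(C)C)C(C)C | intermediate
24 | methyl 5-{(1S,5S,6R)-5,6-dimethyl-6-[(3R)-3-methyl-5-(triisopropylsilyloxy)pentyl]-2-(trifluoromethylsulfonyloxy)cyclohex-2-en-1-yl}-2-methylpentanoate | COC(=O)C(C)CCC[C@@H]1C(OS(=O)(=O)C(F)(F)F)=CC[C@H](C)[C@@]1(C)CC[C@@H](C)CCO[Si](C(C)C)(C(C)C)C(C)C | intermediate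
25 | lithium ester enolate of 24 | COC(O[Li])=C(C)CCC[C@@H]1C(OS(=O)(=O)C(F)(F)F)=CC[C@H](C)[C@@]1(C)CC[C@@H](C)CCO[Si](C(C)C)(C(C)C)C(C)C | intermediate
26 | methyl (4R,8S,9R,10S,13R)-15-(triisopropylsilyloxy)halim-5-en-18-oate | COC(=O)[C@]1(C)CCC[C@@H]2C1=CC[C@H](C)[C@@]2(C)CC[C@@H](C)CCO[Si](C(C)C)(C(C)C)C(C)C | intermediate
27 | (4R,8S,9R,10S,13R)-15-(triisopropylsilyloxy)halim-5-en-18-ol | OC[C@]1(C)CCC[C@@H]2C1=CC[C@H](C)[C@@]2(C)CC[C@@H](C)CCO[Si](C(C)C)(C(C)C)C(C)C | intermediate
28 | (4R,8S,9R,10S,13R)-18-acetoxy-15-(triisopropylsilyloxy)halim-5-ene | CC(=O)OC[C@]1(C)CCC[C@@H]2C1=CC[C@H](C)[C@@]2(C)CC[C@@H](C)CCO[Si](C(C)C)(C(C)C)C(C)C | intermediate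
29 | (4R,8S,9R,10S,13R)-18-acetoxyhalim-5-en-15-ol | CC(=O)OC[C@]1(C)CCC[C@@H]2C1=CC[C@H](C)[C@@]2(C)CC[C@@H](C)CCO | intermediate
30 | (4R,8S,9R,10S,13R)-18-acetoxyhalim-5-en-15-al | CC(=O)OC[C@]1(C)CCC[C@@H]2C1=CC[C@H](C)[C@@]2(C)CC[C@@H](C)CC=O | intermediate
31 | (4R,8S,9R,10S,13R)-18-acetoxyhalim-5-en-15-oic acid, CNP0148247.1 | CC(=O)OC[C@]1(C)CCC[C@@H]2C1=CC[C@H](C)[C@@]2(C)CC[C@@H](C)CC(=O)O | target

**Count and risks**

Total step count: 20. Longest linear sequence: 17 steps (steps 4–20, from 3-methylglutaric anhydride).

Steps most likely to fail: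

1. Step 16. The reductive elimination to a quaternary carbon may be slow, so that β-hydride elimination or loss of the triflate takes over, and the two faces of the enolate carbon may be poorly distinguished, giving both C4 epimers. The fallback sets out from 19 and comes back at 26, and forms the ring before the quaternary centre. Cross-metathesis of 19 with methyl but-3-enoate would give the unbranched enone ester F1, and hydrogenation as in step 14 the keto ester F2. KHMDS converts F2 into the potassium enolate F3, which PhNTf2 traps as the enol triflate F4. LiHMDS (2.2 equiv) then forms the lithium ester enolate F5, which the same palladium catalyst cyclises at a tertiary instead of a quaternary carbon to the β,γ-unsaturated bicyclic ester F6 (either C4 epimer). LDA deprotonates C4 of F6 to the extended lithium enolate F7. Methyl iodide should alkylate F7 at C4 from the equatorial direction, away from the axial hydrogens on C10 and C2, as is usual for exocyclic ester enolates of six-membered rings. That places the methyl group equatorial and the ester axial, which is 26.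

2. Step 12. Deprotonation of the hindered C10–H may be incomplete, and the proton may be delivered with low facial selectivity or first to oxygen, so that the C10 epimers equilibrate. The fallback sets out from 17 and comes back at 19, and replaces substrate control by catalyst control. The dienolate 18 made from 17 is O-acylated with allyl chloroformate to the allyl dienyl carbonate F8. Pd2(dba)3 with a chiral phosphinooxazoline ligand and formic acid then effects decarboxylative protonation, in which the palladium enolate is protonated under control of the ligand (enantiomer matched to the substrate bias), to give 19.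

3. Step 10. Conjugate addition to the hindered β,β-disubstituted enone may stall, the Grignard reagent may couple with allyl bromide, and proton transfer between product and enolate may lead to over-allylation or incomplete trapping. The fallback sets out from 4 and 11 and comes back at 14, and separates the two bond formations. The copper-catalysed addition is run with chlorotrimethylsilane, which accelerates the addition and delivers the trimethylsilyl enol ether F9. Methyllithium then liberates the lithium enolate F10 regiospecifically, and allyl bromide in THF/DMPU gives 14.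

**Further compounds**

F1 | step 16 | methyl (3E)-5-{(1S,5S,6R)-5,6-dimethyl-6-[(3R)-3-methyl-5-(triisopropylsilyloxy)pentyl]-2-oxocyclohex-3-en-1-yl}pent-3-enoate | COC(=O)C/C=C/C[C@@H]1C(=O)C=C[C@H](C)[C@@]1(C)CC[C@@H](C)CCO[Si](C(C)C)(C(C)C)C(C)C
F2 | step 16 | methyl 5-{(1S,2R,3S)-2,3-dimethyl-2-[(3R)-3-methyl-5-(triisopropylsilyloxy)pentyl]-6-oxocyclohexyl}pentanoate | COC(=O)CCCC[C@@H]1C(=O)CC[C@H](C)[C@@]1(C)CC[C@@H](C)CCO[Si](C(C)C)(C(C)C)C(C)C
F3 | step 16 | potassium C5–C6 enolate of F2 | COC(=O)CCCC[C@@H]1C(O[K])=CC[C@H](C)[C@@]1(C)CC[C@@H](C)CCO[Si](C(C)C)(C(C)C)C(C)C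
F4 | step 16 | C5–C6 enol triflate of F2 | COC(=O)CCCC[C@@H]1C(OS(=O)(=O)C(F)(F)F)=CC[C@H](C)[C@@]1(C)CC[C@@H](C)CCO[Si](C(C)C)(C(C)C)C(C)C
F5 | step 16 | lithium ester enolate of F4 | COC(O[Li])=CCCC[C@@H]1C(OS(=O)(=O)C(F)(F)F)=CC[C@H](C)[C@@]1(C)CC[C@@H](C)CCO[Si](C(C)C)(C(C)C)C(C)C
F6 | step 16 | methyl (8S,9R,10S,13R)-19-nor-15-(triisopropylsilyloxy)halim-5-en-18-oate, C4 epimers | COC(=O)C1CCC[C@@H]2C1=CC[C@H](C)[C@@]2(C)CC[C@@H](C)CCO[Si](C(C)C)(C(C)C)C(C)C
F7 | step 16 | extended lithium enolate of F6 (C4 trigonal) | COC(O[Li])=C1CCC[C@@H]2C1=CC[C@H](C)[C@@]2(C)CC[C@@H](C)CCO[Si](C(C)C)(C(C)C)C(C)C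
F8 | step 12 | allyl dienyl carbonate of 17 (C5–C10 enol carbonate) | C=CCC1=C(OC(=O)OCC=C)C=C[C@H](C)[C@@]1(C)CC[C@@H](C)CCO[Si](C(C)C)(C(C)C)C(C)C
F9 | step 10 | trimethylsilyl C5–C10 enol ether of the conjugate adduct | C1=C(O[Si](C)(C)C)CC[C@H](C)[C@@]1(C)CC[C@@H](C)CCO[Si](C(C)C)(C(C)C)C(C)C
F10 | step 10 | lithium C5–C10 enolate of the conjugate adduct | C1=C(O[Li])CC[C@H](C)[C@@]1(C)CC[C@@H](C)CCO[Si](C(C)C)(C(C)C)C(C)C
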